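**Retrosynthetic overview**
1. Target 10 ⇐ tris-MOM flavonol 9 by loss of three MOM groups (same pot).
2. 9 ⇐ chalcone 6: the pyranone ring is closed last through two C–O bonds (O1–C2 by phenoxide oxa-Michael addition, C3–O by enolate aminoxylation and N–O fragmentation).
3. 6 ⇐ aryl methyl ketone 4 + aldehyde 5 (Claisen–Schmidt condensation).
4. 4 ⇐ 3 (selective bis-MOM protection) ⇐ 1 + two prenyl bromide 2 (double C-prenylation).
5. Ring order: rings A and B are bought as arenes; ring C (4H-pyran-4-one) is the only ring formed, in the last step.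

Assumptions: the target has no stereocentre and no stereogenic double bond, so no stereocontrol is needed. 4-(Methoxymethoxy)benzaldehyde is taken as a catalogue compound.

**Step 1**
Reactants: 1 2,4,6-trihydroxyacetophenone; 2 prenyl bromide (2.2 equiv)
Product: 3 3,5-diprenyl-2,4,6-trihydroxyacetophenone
Conditions: 10% aq. KOH, 0 °C → rt, slow addition of 2; acidify, chromatography
Reagents that add atoms: none
Why: C-alkylation of the phloroglucinol phenoxide in water (hydrogen-bonded oxygen favours attack through carbon); the two free ring positions are equivalent, so bis-alkylation gives one regioisomer, separated from mono-, O- and gem-dialkylated by-products.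

**Step 2**
Reactants: 3 3,5-diprenyl-2,4,6-trihydroxyacetophenone
Product: 4 1-[2-hydroxy-4,6-bis(methoxymethoxy)-3,5-bis(3-methylbut-2-en-1-yl)phenyl]ethan-1-one
Conditions: MOMCl (2.3 equiv), i-Pr2NEt (3 equiv), CH2Cl2, 0 °C → rt
Reagents that add atoms: chloromethyl methyl ether (MOMCl), COCCl
Why: Williamson-type acetal protection; the ortho-hydroxyl hydrogen-bonded to the acetyl carbonyl is unreactive under amine-base conditions, so protection stops at the 4,6-bis-MOM ether.

**Step 3**
Reactants: 4 bis-MOM ketone; 5 4-(methoxymethoxy)benzaldehyde (1.3 equiv)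
Product: 6 (E)-1-[2-hydroxy-4,6-bis(methoxymethoxy)-3,5-bis(3-methylbut-2-en-1-yl)phenyl]-3-[4-(methoxymethoxy)phenyl]prop-2-en-1-one
Conditions: KOH (50% aq., excess), EtOH, rt, 24–48 h; cold neutral work-up
Reagents that add atoms: none
Why: Claisen–Schmidt aldol condensation; E1cB dehydration gives the conjugated E-enone, and MOM ethers and prenyl groups are inert to base (any flavanone 7 formed on work-up is on the pathway of step 4).

**Step 4**
Reactants: 6 2'-hydroxychalcone
Product: 10 6,8-diprenylkaempferol, via flavanone 7 (not isolated), via 3-anilinooxyflavanone 8 (not isolated), via tris-MOM flavonol 9 (not isolated)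
Conditions: PhNO (1.2 equiv, slow addition), DBU (2.2 equiv), THF, 0 °C → rt, Ar, dark; then 3 M HCl–MeOH, 45 °C
Reagents that add atoms: nitrosobenzene, O=Nc1ccccc1
Why: Proposed new method: a nitroso variant of the Algar–Flynn–Oyamada (AFO) oxidative cyclization. DBU ionizes the 2'-OH and the phenoxide closes by 6-endo oxa-Michael addition (O1–C2 bond) to the enolate of flavanone 7. The enolate carbon is trapped by the nitroso oxygen (O-selective nitroso aldol, C3–O bond) to give 8; the paired amidinium N–H can protonate nitrogen in the transition state as the acid does in enamine aminoxylations, and no metal ion is present to steer attack to nitrogen. DBU then removes the acidic C3–H of 8 with N–O cleavage (Kornblum–DeLaMare-type fragmentation, aniline leaving) to the 3,4-dione, which tautomerizes to the aromatic flavonol 9. Nitrosobenzene is purely electrophilic, so it cannot epoxidize the enone (the origin of aurones from 6'-alkoxychalcones under alkaline H2O2) and does not epoxidize the prenyl alkenes as peracids or dioxiranes would. Closest known reactions: AFO reaction, tandem conjugate addition/enolate oxidation, amine-mediated α-aminoxylation with nitrosobenzene, Kornblum–DeLaMare rearrangement. Methanolic HCl then removes the three MOM acetals by transacetalization under conditions routinely tolerated by prenyl phenols; the C2/C3 stereocentres of 7 and 8 are transient and erased on aromatization.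

**Compound list**
1 | 2,4,6-trihydroxyacetophenone (phloracetophenone) | CC(=O)c1c(O)cc(O)cc1O | starting material
2 | 1-bromo-3-methylbut-2-ene (prenyl bromide) | CC(C)=CCBr | starting material
3 | 1-[2,4,6-trihydroxy-3,5-bis(3-methylbut-2-en-1-yl)phenyl]ethan-1-one | CC(=O)c1c(O)c(CC=C(C)C)c(O)c(CC=C(C)C)c1O | intermediate
4 | 1-[2-hydroxy-4,6-bis(methoxymethoxy)-3,5-bis(3-methylbut-2-en-1-yl)phenyl]ethan-1-one | CC(=O)c1c(O)c(CC=C(C)C)c(OCOC)c(CC=C(C)C)c1OCOC | intermediate
5 | 4-(methoxymethoxy)benzaldehyde | COCOc1ccc(C=O)cc1 | starting material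
6 | (E)-1-[2-hydroxy-4,6-bis(methoxymethoxy)-3,5-bis(3-methylbut-2-en-1-yl)phenyl]-3-[4-(methoxymethoxy)phenyl]prop-2-en-1-one | COCOc1ccc(/C=C/C(=O)c2c(O)c(CC=C(C)C)c(OCOC)c(CC=C(C)C)c2OCOC)cc1 | intermediate
7 | 5,7-bis(methoxymethoxy)-2-[4-(methoxymethoxy)phenyl]-6,8-bis(3-methylbut-2-en-1-yl)chroman-4-one (racemic; reacts on as its amidinium enolate) | COCOc1ccc(cc1)C1CC(=O)c2c(OCOC)c(CC=C(C)C)c(OCOC)c(CC=C(C)C)c2O1 | intermediate (not isolated)
8 | (2R*,3R*)-3-(anilinooxy)-5,7-bis(methoxymethoxy)-2-[4-(methoxymethoxy)phenyl]-6,8-bis(3-methylbut-2-en-1-yl)chroman-4-one (racemic, trans expected; one enantiomer drawn) | COCOc1ccc(cc1)[C@H]1Oc2c(CC=C(C)C)c(OCOC)c(CC=C(C)C)c(OCOC)c2C(=O)[C@@H]1ONc1ccccc1 | intermediate (not isolated)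
9 | 3-hydroxy-5,7-bis(methoxymethoxy)-2-[4-(methoxymethoxy)phenyl]-6,8-bis(3-methylbut-2-en-1-yl)-4H-chromen-4-one | COCOc1ccc(cc1)-c1oc2c(CC=C(C)C)c(OCOC)c(CC=C(C)C)c(OCOC)c2c(=O)c1O | intermediate (not isolated)
10 | 6,8-diprenylkaempferol, 3,5,7-trihydroxy-2-(4-hydroxyphenyl)-6,8-bis(3-methylbut-2-en-1-yl)-4H-chromen-4-one (achiral) | CC(C)=CCc1c(O)c(CC=C(C)C)c2oc(-c3ccc(O)cc3)c(O)c(=O)c2c1O | target

**Totals**
Total step count: 4. Longest linear sequence: 4 (1 → 3 → 4 → 6 → 10).

**Three steps most likely to fail**

Step 1 (double C-prenylation). The risk is a statistical mixture of mono-, di-, gem-di- and O-prenylated products, so the yield of 3 is modest. The fallback sets out from 1 and comes back at 3. It replaces phenoxide alkylation by an acid-mediated Friedel–Crafts prenylation: 2-methylbut-3-en-2-ol with BF3·OEt2 in dioxane at room temperature generates the prenyl cation, which substitutes the two free ring positions. This route makes no new compound (F0); recovered mono-prenyl material is resubmitted.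

Step 3 (Claisen–Schmidt condensation). The ketone is flanked by two ortho substituents and is present as a deactivating phenoxide, so condensation may stall. The fallback sets out from 4 (with 5) and comes back at 6. It is a directed aldol: 4 is converted with LiHMDS (2.2 equiv, THF, −78 °C) into the phenoxide–enolate dianion and treated with 5 to give the aldol adduct 3-hydroxy-1-[2-hydroxy-4,6-bis(methoxymethoxy)-3,5-bis(3-methylbut-2-en-1-yl)phenyl]-3-[4-(methoxymethoxy)phenyl]propan-1-one F1. This is dehydrated separately with MsCl/Et3N (benzylic mesylate, E1cB elimination) to the E-chalcone 6.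

Step 4 (new nitroso oxidative cyclization, then deprotection). The main risks are attack of the enolate on nitrogen of nitrosobenzene (leading to a 3-anilinoflavone), slow trapping of the low-concentration enolate, and acid-induced chroman formation if the HCl stage is overheated. The fallback uses known chemistry, sets out from 6 and comes back at 10:
- The 2'-OH is capped (MOMCl, NaH, DMF, 0 °C) to give the tetra-MOM chalcone (E)-1-[2,4,6-tris(methoxymethoxy)-3,5-bis(3-methylbut-2-en-1-yl)phenyl]-3-[4-(methoxymethoxy)phenyl]prop-2-en-1-one F2.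
- Weitz–Scheffer epoxidation (30% H2O2, aq. NaOH, MeOH–THF, 0 °C → rt; nucleophilic, so the prenyl alkenes are untouched) gives the trans-epoxide [3-[4-(methoxymethoxy)phenyl]oxiran-2-yl][2,4,6-tris(methoxymethoxy)-3,5-bis(3-methylbut-2-en-1-yl)phenyl]methanone F3.
- 3 M HCl–MeOH at 45 °C removes the MOM groups and lets the freed 2'-OH open the epoxide at the benzylic carbon (6-endo) to give trans-6,8-diprenyldihydrokaempferol F4.
- F4 is dehydrogenated to 10 by aerial oxidation in cold dilute aqueous–methanolic base (alternatively hot aqueous sodium bisulfite). These classical dihydroflavonol-to-flavonol methods need no halogen or quinone and so spare the prenyl groups.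

**Further compounds**
F0 | step 1 | none | none
F1 | step 3 | 3-hydroxy-1-[2-hydroxy-4,6-bis(methoxymethoxy)-3,5-bis(3-methylbut-2-en-1-yl)phenyl]-3-[4-(methoxymethoxy)phenyl]propan-1-one (racemic) | COCOc1ccc(cc1)C(O)CC(=O)c1c(O)c(CC=C(C)C)c(OCOC)c(CC=C(C)C)c1OCOC
F2 | step 4 | (E)-1-[2,4,6-tris(methoxymethoxy)-3,5-bis(3-methylbut-2-en-1-yl)phenyl]-3-[4-(methoxymethoxy)phenyl]prop-2-en-1-one | COCOc1ccc(/C=C/C(=O)c2c(OCOC)c(CC=C(C)C)c(OCOC)c(CC=C(C)C)c2OCOC)cc1
F3 | step 4 | trans-[3-[4-(methoxymethoxy)phenyl]oxiran-2-yl][2,4,6-tris(methoxymethoxy)-3,5-bis(3-methylbut-2-en-1-yl)phenyl]methanone (racemic; one enantiomer drawn) | COCOc1ccc(cc1)[C@@H]1O[C@H]1C(=O)c1c(OCOC)c(CC=C(C)C)c(OCOC)c(CC=C(C)C)c1OCOC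
F4 | step 4 | (2R*,3R*)-3,5,7-trihydroxy-2-(4-hydroxyphenyl)-6,8-bis(3-methylbut-2-en-1-yl)chroman-4-one (racemic trans; one enantiomer drawn) | Oc1ccc(cc1)[C@H]1Oc2c(CC=C(C)C)c(O)c(CC=C(C)C)c(O)c2C(=O)[C@@H]1O
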